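**Plan**
Retrosynthesis: C16=C17 is cut first (α-methylenation), then C12–C13 (radical closure of ring C). Next come C13=C16, C8–C15 and C8–C14 (spiro ring D by aldol, allylation and metathesis), C9–C11 (conjugate addition), C8=C9 (lactone by metathesis), and C5–C10 with C3–C4 (ring A by [4+2]).
Forward: ring A by cycloaddition, then C4 methyl and C10 allyl, reduction, the 7,20-lactone, the C9 two-carbon chain, spiro cyclopentenone ring D, ring C, and last the exocyclic methylene.
Enabling feature: through C16, bridgehead C13 is the β-carbon of the C15 ketone. A cyclopent-2-enone ring D (C16=C13) spiro-fused at quaternary C8 can therefore accept a C12 radical held on C9, and the ring that forms (C8, C9, C11, C12, C13, C14) is six-membered.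
Stereochemistry: C5 comes from an amine-catalysed cycloaddition. C4, C10 and C1 are relayed from C5 (alkylations anti to the C5 substituent, axial hydride delivery). C9 is set by cuprate addition on the lactone face next to O1, C8 by aldol anti to the C9 chain, and C13 by the tether from C8/C9.
O1 and O19 are carried as triethylsilyl ethers through the enolate chemistry and become the acetates just before the radical step.

Key step: step 24

Remark: locants C1–C20 are the ent-kaurane numbers of the target; α is the ring A face that carries C20 and β the face that carries C9. TBDPS = tert-butyldiphenylsilyl, TES = triethylsilyl, TBS = tert-butyldimethylsilyl. Methyl 5-methoxy-3-oxopentanoate and (E)-but-2-ene-1,4-diol are assumed to be catalogue chemicals.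

**Route**

Step 1
Reactants: 1 (E)-but-2-ene-1,4-diol
Product: 2 (E)-4-(TBDPS-oxy)but-2-en-1-ol
Conditions: NaH (1.0 equiv), THF, 0 °C; then tert-butyl(chloro)diphenylsilane
Reagents that add atoms: tert-butyl(chloro)diphenylsilane, CC(C)(C)[Si](Cl)(c1ccccc1)c1ccccc1
Why: Silylation of the monosodium alkoxide of a symmetrical diol is a standard way to protect one of two equivalent hydroxyl groups.

Step 2
Reactants: 2 (E)-4-(TBDPS-oxy)but-2-en-1-ol
Product: 3 (E)-4-(TBDPS-oxy)but-2-enal
Conditions: MnO2, CH2Cl2, rt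
Reagents that add atoms: none
Why: MnO2 oxidises allylic alcohols selectively to enals and leaves the silyl ether and the E double bond untouched.

Step 3
Reactants: 4 methyl 5-methoxy-3-oxopentanoate
Product: 5 methyl 3-oxopent-4-enoate (Nazarov reagent)
Conditions: TsOH·H2O (cat.), toluene, 110 °C, methanol distilled off; product distilled and used at once
Reagents that add atoms: none
Why: Acid-catalysed β-elimination of methanol from a β-methoxy ketone releases the vinyl ketone.

Step 4
Reactants: 5 methyl 3-oxopent-4-enoate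
Product: 6 methyl (2Z)-3-(TBS-oxy)penta-2,4-dienoate
Conditions: tert-butyldimethylsilyl triflate, Et3N, CH2Cl2, 0 °C
Reagents that add atoms: tert-butyldimethylsilyl trifluoromethanesulfonate, CC(C)(C)[Si](C)(C)OS(=O)(=O)C(F)(F)F
Why: Soft enolisation of the β-keto ester gives the O-silyl dienol ether; the Z isomer, with the ester on the outside of the diene, is the one able to reach the s-cis form.

Step 5
Reactants: 3 (E)-4-(TBDPS-oxy)but-2-enal; 6 methyl (2Z)-3-(TBS-oxy)penta-2,4-dienoate
Product: 8 ring A keto aldehyde (methyl 6-(TBDPS-oxymethyl)-5-formyl-2-oxocyclohexane-1-carboxylate; C6 on the α face of C5), via cycloadduct silyl enol ether 7 (not isolated)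
Conditions: (S)-2-[diphenyl(trimethylsilyloxy)methyl]pyrrolidine (20 mol%), CF3CO2H (20 mol%), toluene, −20 °C; then 1 M HCl, THF, 0 °C
Reagents that add atoms: none
Why: Iminium-catalysed Diels–Alder reaction of an enal with a 2-silyloxy diene: the CPh2(OSiMe3) group shields the Re face of C5 in the E-iminium ion, so the nucleophilic diene terminus C10 bonds to the Si face and fixes C5; the silyloxy group ends para to the formyl carbon (formyl on C4), and C4 and C10 stay epimerisable and are set later.

Step 6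
Reactants: 8 ring A keto aldehyde; 9 iodomethane
Product: 10 C4-methyl keto aldehyde (methyl 6-(TBDPS-oxymethyl)-5-formyl-5-methyl-2-oxocyclohexane-1-carboxylate; CH3 β, CHO α)
Conditions: NaH, THF, 0 °C; KN(SiMe3)2, −78 °C; MeI (1.0 equiv), −78 to −30 °C; AcOH
Reagents that add atoms: iodomethane (9), CI
Why: In the dianion the β-keto ester is tied up as its enolate and the less stabilised aldehyde enolate at C4 is methylated first (regioselective dianion alkylation); allylic strain forces the C5 side chain axial, so MeI enters anti to it and the methyl group ends trans to C6.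

Step 7
Reactants: 10 C4-methyl keto aldehyde; 11 allyl bromide
Product: 12 C10-allyl keto aldehyde (methyl 1-allyl-6-(TBDPS-oxymethyl)-5-formyl-5-methyl-2-oxocyclohexane-1-carboxylate; allyl β, CO2Me α)
Conditions: NaH, THF, 0 °C; allyl bromide, rt
Reagents that add atoms: allyl bromide (11), C=CCBr
Why: C-alkylation of a cyclic β-keto ester enolate creates quaternary C10; the allyl group enters anti to the adjacent C5 side chain and to the axial C4 formyl group, which leaves the ester (future C20) cis to C6.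

Step 8
Reactants: 12 C10-allyl keto aldehyde
Product: 13 C10-propenyl keto aldehyde ((E)-prop-1-enyl in place of allyl; geometry irrelevant)
Conditions: RuHCl(CO)(PPh3)3 (5 mol%), toluene, 80 °C
Reagents that add atoms: none
Why: Ruthenium hydride catalysed migration of a terminal double bond by one position turns the allyl group into the alkenyl group (C9=) needed for six-membered lactone formation; the quaternary carbon stops further migration.

Step 9
Reactants: 13 C10-propenyl keto aldehyde
Product: 14 triol (1α-OH, C19 OH, C20 OH; C6 OTBDPS)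
Conditions: LiAlH4, THF, −78 to 0 °C; aqueous potassium sodium tartrate
Reagents that add atoms: none
Why: Hydride reduction of aldehyde, ketone and ester; at C1 the hydride attacks axially from the β face, away from the axial C10 carboxyl group, giving the equatorial 1α-alcohol cis to C20.

Step 10
Reactants: 14 triol
Product: 17 19-O-TES diol (1α-OH and C20 OH free), via cyclic phenylboronate 15 (not isolated), via cyclic phenylboronate triethylsilyl ether 16 (not isolated)
Conditions: PhB(OH)2, MgSO4, CH2Cl2, rt; then imidazole, Et3SiCl, 0 °C; then aqueous sorbitol, Na2CO3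
Reagents that add atoms: chlorotriethylsilane, CC[Si](Cl)(CC)CC
Why: The cis-1,3-diol O1/O20 is masked in the flask as a six-membered boronate so that only the C19 hydroxyl is silylated, and mild aqueous diol exchange then frees the 1,3-diol (transient boronate protection).

Step 11
Reactants: 17 19-O-TES diol; 18 acryloyl chloride
Product: 19 20-O-acrylate (1α-OH free)
Conditions: acryloyl chloride (1.05 equiv), iPr2NEt, CH2Cl2, −78 °C
Reagents that add atoms: acryloyl chloride (18), C=CC(=O)Cl
Why: Acylation at low temperature takes the primary C20 hydroxyl in preference to the secondary C1 hydroxyl flanked by quaternary C10.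

Step 12
Reactants: 19 20-O-acrylate
Product: 20 1-O-TES 20-O-acrylate
Conditions: triethylsilyl triflate, 2,6-lutidine, CH2Cl2, −78 °C
Reagents that add atoms: triethylsilyl trifluoromethanesulfonate, CC[Si](CC)(CC)OS(=O)(=O)C(F)(F)F
Why: Silyl triflate with a hindered base silylates the hindered secondary alcohol quickly and without acyl migration.

Step 13
Reactants: 20 1-O-TES 20-O-acrylate
Product: 21 unsaturated spirolactone (7,20-olide with C8=C9; C10 spiro)
Conditions: second-generation Grubbs catalyst RuCl2(=CHPh)(PCy3)(H2IMes) (5 mol%), toluene, 80 °C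
Reagents that add atoms: none
Why: Ring-closing metathesis of the acrylate with the propenyl group on quaternary C10 gives the α,β-unsaturated δ-lactone and propene.

Step 14
Reactants: 21 unsaturated spirolactone; 22 vinylmagnesium bromide
Product: 24 C9-vinyl lactone (vinyl on the lactone face that carries C1), via trimethylsilyl ketene acetal 23 (not isolated)
Conditions: vinylmagnesium bromide, CuBr·SMe2 (10 mol%), Me3SiCl, THF, −78 to −40 °C; then aqueous NH4Cl
Reagents that add atoms: vinylmagnesium bromide (22), C=C[Mg]Br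
Why: Copper-catalysed, chlorosilane-accelerated conjugate addition of a Grignard reagent; C9 lies between the equatorial O1 substituent and the equatorial C6 methylene, and the vinyl group should enter past the smaller O–Si side, cis to C1.

Step 15
Reactants: 24 C9-vinyl lactone
Product: 26 C12 primary alcohol (C9 bears CH2CH2OH), via B-alkyl-9-BBN borane 25 (not isolated)
Conditions: 9-BBN, THF, 0 °C to rt; then NaBO3·4H2O, H2O
Reagents that add atoms: sodium perborate, [Na+].[O-]OB=O
Why: Anti-Markovnikov hydroboration of the only alkene, followed by perborate oxidation, which is mild enough to spare the lactone.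

Step 16
Reactants: 26 C12 primary alcohol
Product: 27 tris-TES lactone (O1, O19, O12 as TES ethers)
Conditions: Et3SiCl, imidazole, CH2Cl2, 0 °C
Reagents that add atoms: chlorotriethylsilane, CC[Si](Cl)(CC)CC
Why: Standard silylation of a primary alcohol; the C12 oxygen must be masked before enolate formation and metathesis.

Step 17
Reactants: 27 tris-TES lactone; 11 allyl bromide
Product: 28 C8-allyl lactone (C8 epimers; both serve)
Conditions: LiN(iPr)2, THF, −78 °C; allyl bromide, DMPU, −78 to −40 °C
Reagents that add atoms: allyl bromide (11), C=CCBr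
Why: Alkylation of the lactone lithium enolate installs C14 and C13; the configuration at C8 does not matter because C8 is enolised again in the next step.

Step 18
Reactants: 28 C8-allyl lactone; 29 acrolein
Product: 30 aldol adduct (C8 quaternary: allyl cis to the C9 chain, CH(OH)CH=CH2 trans to it; carbinol epimers)
Conditions: LiN(iPr)2, THF, −78 °C; acrolein, −78 °C; AcOH at −78 °C
Reagents that add atoms: acrolein (29), C=CC=O
Why: Aldol addition of the fully substituted lactone enolate to acrolein; the aldehyde approaches the enolate face opposite the adjacent C9 side chain and the C1 oxygen substituent, which places C15 anti to C11, and the cold acidic quench prevents retro-aldol cleavage.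

Step 19
Reactants: 30 aldol adduct
Product: 31 spiro cyclopentenol (ring D: C8, C14, C13=C16, C15-OH)
Conditions: second-generation Grubbs catalyst RuCl2(=CHPh)(PCy3)(H2IMes) (3 mol%), CH2Cl2, 40 °C
Reagents that add atoms: none
Why: Ring-closing metathesis of the geminal allyl and vinyl carbinol groups gives the spiro cyclopent-3-enol; no other alkene is present.

Step 20
Reactants: 31 spiro cyclopentenol
Product: 32 spiro cyclopentenone (C15 ketone, C16=C13)
Conditions: Dess–Martin periodinane, pyridine, CH2Cl2, 0 °C to rt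
Reagents that add atoms: none
Why: Oxidation of the allylic alcohol gives the conjugated enone and removes the uncontrolled carbinol centre.

Step 21
Reactants: 32 spiro cyclopentenone
Product: 33 enone triol (1α-OH, C19 OH, C12 OH; C6 OTBDPS kept)
Conditions: pyridinium p-toluenesulfonate (20 mol%), MeOH–CH2Cl2, rt
Reagents that add atoms: none
Why: Mild acidic methanolysis removes triethylsilyl ethers and leaves the far more stable TBDPS ether; acid is chosen to avoid base-promoted acyl migration of the lactone to the free 1-hydroxyl.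

Step 22
Reactants: 33 enone triol
Product: 34 C12 iodide diol
Conditions: PPh3, I2, imidazole, CH2Cl2, 0 °C
Reagents that add atoms: iodine, II
Why: Appel iodination takes the unhindered primary C12 alcohol; the neopentyl C19 alcohol and the hindered secondary C1 alcohol cannot undergo the substitution.

Step 23
Reactants: 34 C12 iodide diol; 35 acetic anhydride
Product: 36 iodo diacetate (spiro cyclopentenone lactone with C9 iodoethyl chain, 1α-OAc, 19-OAc, 6-OTBDPS)
Conditions: Ac2O, pyridine, DMAP (cat.), CH2Cl2, 0 °C to rt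
Reagents that add atoms: acetic anhydride (35), CC(=O)OC(C)=O
Why: DMAP-catalysed acetylation installs both acetates of the target once no further strong base is needed.

Step 24
Reactants: 36 iodo diacetate
Product: 37 bicyclo[3.2.1]octanone spirolactone (ring C closed; C16 is CH2)
Conditions: (Me3Si)3SiH, AIBN (20 mol%), toluene (5 mM), 85 °C, slow addition
Reagents that add atoms: none
Why: Iodine abstraction from C12 by the (Me3Si)3Si radical gives a primary alkyl radical that adds to C13, the β-carbon of the cyclopentenone, and the C16 α-keto radical then takes hydrogen from the silane and carries the chain. The closest known reaction type is the reductive cyclisation of alkyl iodides onto cycloalkenones (intramolecular Giese addition) used to build bridged bicyclic ketones. Ring C (C8, C9, C11, C12, C13, C14) closes in the 6-exo-trig mode, the C13=C16 bond lying outside the new ring. The new stereocentre C13 is fixed by the spiro centre C8, because the C9 tether can reach the enone only from the ring D face that carries C9. The step needs attack at C13 and not at C16, which the match of a nucleophilic radical with the electron-poor β-carbon secures, and it needs cyclisation before hydrogen transfer, which high dilution and slow silane addition secure. Acetates, lactone and silyl ether are inert to silyl radicals.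

Step 25
Reactants: 37 bicyclo[3.2.1]octanone spirolactone; 38 dimethyl(methylidene)ammonium iodide (Eschenmoser's salt)
Product: 39 Mannich base (C16 bears CH2NMe2; C16 epimers)
Conditions: LiN(SiMe3)2, THF, −78 °C; dimethyl(methylidene)ammonium iodide, −78 to 0 °C
Reagents that add atoms: dimethyl(methylidene)ammonium iodide (38), C=[N+](C)C.[I-]
Why: The ketone can enolise only towards C16 (C8 is quaternary) and is far more acidic than the acetates, so the enolate forms selectively and undergoes the Mannich reaction.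

Step 26
Reactants: 39 Mannich base; 9 iodomethane
Product: 41 TBDPS ether of the target (exocyclic C16=C17 enone), via trimethylammonium iodide 40 (not isolated)
Conditions: MeI, CH2Cl2, rt; then aqueous NaHCO3, rt
Reagents that add atoms: none
Why: Quaternisation followed by base-induced β-elimination of trimethylamine is the standard way to turn a Mannich base into an α-methylene ketone.

Step 27
Reactants: 41 TBDPS ether of the target
Product: 42 CNP0105570.2
Conditions: HF·pyridine, pyridine, THF, 0 °C to rt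
Reagents that add atoms: none
Why: Buffered hydrogen fluoride cleaves the primary silyl ether under acidic conditions that spare the acetates, the lactone and the α-methylene ketone.

**Compound list**
1 | (E)-but-2-ene-1,4-diol | OC/C=C/CO | starting material
2 | (E)-4-[(tert-butyldiphenylsilyl)oxy]but-2-en-1-ol | OC/C=C/CO[Si](c1ccccc1)(c1ccccc1)C(C)(C)C | intermediate
3 | (E)-4-[(tert-butyldiphenylsilyl)oxy]but-2-enal | O=C/C=C/CO[Si](c1ccccc1)(c1ccccc1)C(C)(C)C | intermediate
4 | methyl 5-methoxy-3-oxopentanoate | COCCC(=O)CC(=O)OC | starting material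
5 | methyl 3-oxopent-4-enoate | C=CC(=O)CC(=O)OC | intermediate
6 | methyl (2Z)-3-[(tert-butyldimethylsilyl)oxy]penta-2,4-dienoate | C=C/C(O[Si](C)(C)C(C)(C)C)=C/C(=O)OC | intermediate
7 | methyl 2-(TBS-oxy)-6-(TBDPS-oxymethyl)-5-formylcyclohex-2-ene-1-carboxylate (C5 fixed, C4 and C10 not) | COC(=O)C1C(O[Si](C)(C)C(C)(C)C)=CCC(C=O)[C@H]1CO[Si](c2ccccc2)(c2ccccc2)C(C)(C)C | intermediate (not isolated)
8 | methyl 6-(TBDPS-oxymethyl)-5-formyl-2-oxocyclohexane-1-carboxylate (C6 α on C5; C4 and C10 epimerisable) | COC(=O)C1C(=O)CCC(C=O)[C@H]1CO[Si](c2ccccc2)(c2ccccc2)C(C)(C)C | intermediate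
9 | iodomethane | CI | starting material
10 | methyl 6-(TBDPS-oxymethyl)-5-formyl-5-methyl-2-oxocyclohexane-1-carboxylate (C4: CH3 β, CHO α) | COC(=O)C1C(=O)CC[C@@](C)(C=O)[C@H]1CO[Si](c2ccccc2)(c2ccccc2)C(C)(C)C | intermediate
11 | allyl bromide | C=CCBr | starting material
12 | methyl 1-allyl-6-(TBDPS-oxymethyl)-5-formyl-5-methyl-2-oxocyclohexane-1-carboxylate (C10: allyl β, CO2Me α) | C=CC[C@]1(C(=O)OC)C(=O)CC[C@@](C)(C=O)[C@H]1CO[Si](c2ccccc2)(c2ccccc2)C(C)(C)C | intermediate
13 | methyl 6-(TBDPS-oxymethyl)-5-formyl-5-methyl-2-oxo-1-[(E)-prop-1-enyl]cyclohexane-1-carboxylate | C/C=C/[C@]1(C(=O)OC)C(=O)CC[C@@](C)(C=O)[C@H]1CO[Si](c2ccccc2)(c2ccccc2)C(C)(C)C | intermediate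
14 | ring A triol: C10 propenyl (β) and CH2OH (C20, α), 1α-OH, C4 CH3 (β) and CH2OH (C19, α), C5 CH2OTBDPS (α) | C/C=C/[C@]1(CO)[C@@H](O)CC[C@@](C)(CO)[C@H]1CO[Si](c2ccccc2)(c2ccccc2)C(C)(C)C | intermediate
15 | cyclic phenylboronate of 14 across O1 and O20 | C/C=C/[C@]1(COB(c3ccccc3)O2)[C@@H]2CC[C@@](C)(CO)[C@H]1CO[Si](c3ccccc3)(c3ccccc3)C(C)(C)C | intermediate (not isolated)
16 | 19-O-TES ether of boronate 15 | C/C=C/[C@]1(COB(c3ccccc3)O2)[C@@H]2CC[C@@](C)(CO[Si](CC)(CC)CC)[C@H]1CO[Si](c3ccccc3)(c3ccccc3)C(C)(C)C | intermediate (not isolated)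
17 | 19-O-TES diol (1α-OH, C20 OH) | C/C=C/[C@]1(CO)[C@@H](O)CC[C@@](C)(CO[Si](CC)(CC)CC)[C@H]1CO[Si](c2ccccc2)(c2ccccc2)C(C)(C)C | intermediate
18 | acryloyl chloride | C=CC(=O)Cl | starting material
19 | 20-O-acrylate of 17 (1α-OH free) | C/C=C/[C@]1(COC(=O)C=C)[C@@H](O)CC[C@@](C)(CO[Si](CC)(CC)CC)[C@H]1CO[Si](c2ccccc2)(c2ccccc2)C(C)(C)C | intermediate
20 | 1-O-TES 20-O-acrylate | C/C=C/[C@]1(COC(=O)C=C)[C@@H](O[Si](CC)(CC)CC)CC[C@@](C)(CO[Si](CC)(CC)CC)[C@H]1CO[Si](c2ccccc2)(c2ccccc2)C(C)(C)C | intermediate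
21 | unsaturated spirolactone (7,20-olide, C8=C9; O1 and O19 TES, O6 TBDPS) | O=C1OC[C@@]2(C=C1)[C@@H](O[Si](CC)(CC)CC)CC[C@@](C)(CO[Si](CC)(CC)CC)[C@H]2CO[Si](c1ccccc1)(c1ccccc1)C(C)(C)C | intermediate
22 | vinylmagnesium bromide | C=C[Mg]Br | starting material
23 | trimethylsilyl ketene acetal of 24 | C=C[C@@H]1C=C(O[Si](C)(C)C)OC[C@]12[C@@H](O[Si](CC)(CC)CC)CC[C@@](C)(CO[Si](CC)(CC)CC)[C@H]2CO[Si](c1ccccc1)(c1ccccc1)C(C)(C)C | intermediate (not isolated)
24 | C9-vinyl spirolactone (vinyl cis to C1 on the lactone ring) | C=C[C@@H]1CC(=O)OC[C@]12[C@@H](O[Si](CC)(CC)CC)CC[C@@](C)(CO[Si](CC)(CC)CC)[C@H]2CO[Si](c1ccccc1)(c1ccccc1)C(C)(C)C | intermediate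
25 | B-(C12-alkyl)-9-borabicyclo[3.3.1]nonane from 24 | C1CC2CCCC(C1)B2CC[C@@H]1CC(=O)OC[C@]12[C@@H](O[Si](CC)(CC)CC)CC[C@@](C)(CO[Si](CC)(CC)CC)[C@H]2CO[Si](c1ccccc1)(c1ccccc1)C(C)(C)C | intermediate (not isolated)
26 | C9-(2-hydroxyethyl) spirolactone | OCC[C@@H]1CC(=O)OC[C@]12[C@@H](O[Si](CC)(CC)CC)CC[C@@](C)(CO[Si](CC)(CC)CC)[C@H]2CO[Si](c1ccccc1)(c1ccccc1)C(C)(C)C | intermediate
27 | C9-(2-TES-oxyethyl) spirolactone (tris-TES) | CC[Si](CC)(CC)OCC[C@@H]1CC(=O)OC[C@]12[C@@H](O[Si](CC)(CC)CC)CC[C@@](C)(CO[Si](CC)(CC)CC)[C@H]2CO[Si](c1ccccc1)(c1ccccc1)C(C)(C)C | intermediate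
28 | C8-allyl lactone (C8 epimers) | C=CCC1C(=O)OC[C@@]2([C@@H]1CCO[Si](CC)(CC)CC)[C@@H](O[Si](CC)(CC)CC)CC[C@@](C)(CO[Si](CC)(CC)CC)[C@H]2CO[Si](c1ccccc1)(c1ccccc1)C(C)(C)C | intermediate
29 | acrolein | C=CC=O | starting material
30 | C8-allyl C8-(1-hydroxyallyl) lactone (allyl cis to the C9 chain; carbinol epimers) | C=CC[C@]1(C(O)C=C)C(=O)OC[C@@]2([C@@H]1CCO[Si](CC)(CC)CC)[C@@H](O[Si](CC)(CC)CC)CC[C@@](C)(CO[Si](CC)(CC)CC)[C@H]2CO[Si](c1ccccc1)(c1ccccc1)C(C)(C)C | intermediate
31 | spiro cyclopent-3-enol lactone (C15 carbinol epimers) | OC1C=CC[C@@]12C(=O)OC[C@@]3([C@@H]2CCO[Si](CC)(CC)CC)[C@@H](O[Si](CC)(CC)CC)CC[C@@](C)(CO[Si](CC)(CC)CC)[C@H]3CO[Si](c1ccccc1)(c1ccccc1)C(C)(C)C | intermediate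
32 | spiro cyclopent-2-enone lactone, tris-TES | O=C1C=CC[C@@]12C(=O)OC[C@@]3([C@@H]2CCO[Si](CC)(CC)CC)[C@@H](O[Si](CC)(CC)CC)CC[C@@](C)(CO[Si](CC)(CC)CC)[C@H]3CO[Si](c1ccccc1)(c1ccccc1)C(C)(C)C | intermediate
33 | spiro cyclopentenone lactone triol (1α-OH, C19 OH, C12 OH) | O=C1C=CC[C@@]12C(=O)OC[C@@]3([C@@H]2CCO)[C@@H](O)CC[C@@](C)(CO)[C@H]3CO[Si](c1ccccc1)(c1ccccc1)C(C)(C)C | intermediate
34 | C12 iodide diol | O=C1C=CC[C@@]12C(=O)OC[C@@]3([C@@H]2CCI)[C@@H](O)CC[C@@](C)(CO)[C@H]3CO[Si](c1ccccc1)(c1ccccc1)C(C)(C)C | intermediate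
35 | acetic anhydride | CC(=O)OC(C)=O | starting material
36 | spiro cyclopentenone lactone with C9 iodoethyl chain, 1α,19-diacetate, 6-O-TBDPS | O=C1C=CC[C@@]12C(=O)OC[C@@]3([C@@H]2CCI)[C@@H](OC(C)=O)CC[C@@](C)(COC(C)=O)[C@H]3CO[Si](c1ccccc1)(c1ccccc1)C(C)(C)C | intermediate
37 | bicyclo[3.2.1]octanone spirolactone lacking the methylene, 6-O-TBDPS | C1C(=O)[C@]23C[C@H]1CC[C@H]2[C@]1(COC3=O)[C@@H](OC(C)=O)CC[C@@](C)(COC(C)=O)[C@H]1CO[Si](c1ccccc1)(c1ccccc1)C(C)(C)C | intermediate
38 | dimethyl(methylidene)ammonium iodide | C=[N+](C)C.[I-] | starting material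
39 | C16 (dimethylamino)methyl ketone (C16 epimers) | CN(C)CC1C(=O)[C@]23C[C@H]1CC[C@H]2[C@]1(COC3=O)[C@@H](OC(C)=O)CC[C@@](C)(COC(C)=O)[C@H]1CO[Si](c1ccccc1)(c1ccccc1)C(C)(C)C | intermediate
40 | C16 (trimethylammonio)methyl ketone iodide | C[N+](C)(C)CC1C(=O)[C@]23C[C@H]1CC[C@H]2[C@]1(COC3=O)[C@@H](OC(C)=O)CC[C@@](C)(COC(C)=O)[C@H]1CO[Si](c1ccccc1)(c1ccccc1)C(C)(C)C.[I-] | intermediate (not isolated)
41 | 6-O-TBDPS ether of the target | C=C1C(=O)[C@]23C[C@H]1CC[C@H]2[C@]1(COC3=O)[C@@H](OC(C)=O)CC[C@@](C)(COC(C)=O)[C@H]1CO[Si](c1ccccc1)(c1ccccc1)C(C)(C)C | intermediate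
42 | CNP0105570.2 (1α,19-diacetoxy-6-hydroxy-15-oxo-6,7-seco-ent-kaur-16-en-7,20-olide) | C=C1C(=O)[C@]23C[C@H]1CC[C@H]2[C@]1(COC3=O)[C@@H](OC(C)=O)CC[C@@](C)(COC(C)=O)[C@H]1CO | target

**Totals and risks**
Total step count: 27. Longest linear sequence: 25 steps (steps 1, 2 and 5–27, from 1 to 42).

Steps most likely to fail:

1. Step 5. The acidic amine salt may strip the silyl group from diene 6 before cycloaddition; the freed vinyl ketone would then be open to Michael addition followed by closure at the aldehyde carbon, and facial control at C5 could also be poor. The fallback replaces catalyst control by an oxazolidinone auxiliary and a Lewis acid. Enal 3 would be oxidised (NaClO2, NaH2PO4, 2-methylbut-2-ene) to (E)-4-(TBDPS-oxy)but-2-enoic acid F1. Coupling through the pivaloyl mixed anhydride with lithiated (S)-4-benzyloxazolidin-2-one would give the N-enoyl oxazolidinone F2. Me2AlCl-promoted Diels–Alder reaction of the chelated imide with diene 6, on the face away from the benzyl group, would give the cycloadduct silyl enol ether F3, and dilute HCl would turn it into the keto imide F4. LiSEt would give the S-ethyl thioester F5, and Fukuyama reduction (Et3SiH, Pd/C) would return the route at keto aldehyde 8.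

2. Step 14. The vinyl group may be delivered to the C9 face next to C6 instead of the face next to O1, or the neopentyl β-carbon may not react at all. The fallback delivers the two carbons from O1 by a tether. Alcohol 19 would be treated with ethyl vinyl ether and N-bromosuccinimide to give the bromoacetal F6, and ring-closing metathesis as in step 13 would give the unsaturated lactone bromoacetal F7. Ueno–Stork radical cyclisation (Bu3SnH, AIBN, benzene, 80 °C) would join the acetal CH2 to C9 in a 6-exo closure from the O1 face and give the cyclic ethyl acetal F8. Aqueous acid would open it to the lactol F9, losing the 19-O-TES group as well, and NaBH4 would give the triol F10. Silylation of all three hydroxyls with triethylsilyl triflate and 2,6-lutidine would return the route at 27.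

3. Step 18. Acrolein may add to the enolate face on the side of the C9 chain, giving the wrong C8 epimer, or the hindered aldolate may revert by retro-aldol cleavage. The fallback reverses the order in which the two C8 substituents are introduced, so that the same facial preference then gives the needed epimer. Lactone 27 would be deprotonated with LiN(iPr)2 and treated with acrolein to give the C8-H aldol F11, which would be silylated (triethylsilyl triflate, 2,6-lutidine) to the TES ether F12. A second deprotonation and allyl bromide would give the C8-allyl compound F13, and ring-closing metathesis would give the cyclopentenyl TES ether F14. Pyridinium p-toluenesulfonate in methanol would remove all four TES groups to give the tetraol F15, and MnO2, which oxidises only the allylic C15 alcohol, would return the route at 33.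

**Further compounds**
F1 | step 5 | (E)-4-[(tert-butyldiphenylsilyl)oxy]but-2-enoic acid | OC(=O)/C=C/CO[Si](c1ccccc1)(c1ccccc1)C(C)(C)C
F2 | step 5 | (S)-4-benzyl-3-[(E)-4-(TBDPS-oxy)but-2-enoyl]oxazolidin-2-one | O=C(/C=C/CO[Si](c1ccccc1)(c1ccccc1)C(C)(C)C)N1[C@@H](Cc2ccccc2)COC1=O
F3 | step 5 | cycloadduct silyl enol ether carrying the acyl oxazolidinone at C4 | COC(=O)C1C(O[Si](C)(C)C(C)(C)C)=CCC(C(=O)N2[C@@H](Cc3ccccc3)COC2=O)[C@H]1CO[Si](c2ccccc2)(c2ccccc2)C(C)(C)C
F4 | step 5 | keto ester imide | COC(=O)C1C(=O)CCC(C(=O)N2[C@@H](Cc3ccccc3)COC2=O)[C@H]1CO[Si](c2ccccc2)(c2ccccc2)C(C)(C)C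
F5 | step 5 | keto ester S-ethyl thioester | COC(=O)C1C(=O)CCC(C(=O)SCC)[C@H]1CO[Si](c2ccccc2)(c2ccccc2)C(C)(C)C
F6 | step 14 | 1-O-(2-bromo-1-ethoxyethyl) acetal of acrylate 19 | C/C=C/[C@]1(COC(=O)C=C)[C@@H](OC(CBr)OCC)CC[C@@](C)(CO[Si](CC)(CC)CC)[C@H]1CO[Si](c2ccccc2)(c2ccccc2)C(C)(C)C
F7 | step 14 | unsaturated spirolactone bromoacetal | O=C1OC[C@@]2(C=C1)[C@@H](OC(CBr)OCC)CC[C@@](C)(CO[Si](CC)(CC)CC)[C@H]2CO[Si](c1ccccc1)(c1ccccc1)C(C)(C)C
F8 | step 14 | cyclic ethyl acetal bridging O1 and C9 (C11 and C12 in place) | C3[C@@H]1CC(=O)OC[C@]12[C@@H](OC3OCC)CC[C@@](C)(CO[Si](CC)(CC)CC)[C@H]2CO[Si](c1ccccc1)(c1ccccc1)C(C)(C)C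
F9 | step 14 | lactol (C12 hemiacetal with O1; C19 OH free) | C3[C@@H]1CC(=O)OC[C@]12[C@@H](OC3O)CC[C@@](C)(CO)[C@H]2CO[Si](c1ccccc1)(c1ccccc1)C(C)(C)C
F10 | step 14 | lactone triol (1α-OH, C19 OH, C12 OH) | OCC[C@@H]1CC(=O)OC[C@]12[C@@H](O)CC[C@@](C)(CO)[C@H]2CO[Si](c1ccccc1)(c1ccccc1)C(C)(C)C
F11 | step 18 | C8-(1-hydroxyallyl) lactone (C8-H) | C=CC(O)C1C(=O)OC[C@@]2([C@@H]1CCO[Si](CC)(CC)CC)[C@@H](O[Si](CC)(CC)CC)CC[C@@](C)(CO[Si](CC)(CC)CC)[C@H]2CO[Si](c1ccccc1)(c1ccccc1)C(C)(C)C
F12 | step 18 | C8-(1-TES-oxyallyl) lactone | C=CC(O[Si](CC)(CC)CC)C1C(=O)OC[C@@]2([C@@H]1CCO[Si](CC)(CC)CC)[C@@H](O[Si](CC)(CC)CC)CC[C@@](C)(CO[Si](CC)(CC)CC)[C@H]2CO[Si](c1ccccc1)(c1ccccc1)C(C)(C)C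
F13 | step 18 | C8-allyl C8-(1-TES-oxyallyl) lactone | C=CC[C@]1(C(O[Si](CC)(CC)CC)C=C)C(=O)OC[C@@]2([C@@H]1CCO[Si](CC)(CC)CC)[C@@H](O[Si](CC)(CC)CC)CC[C@@](C)(CO[Si](CC)(CC)CC)[C@H]2CO[Si](c1ccccc1)(c1ccccc1)C(C)(C)C
F14 | step 18 | spiro cyclopentenyl TES ether | CC[Si](CC)(CC)OC1C=CC[C@@]12C(=O)OC[C@@]3([C@@H]2CCO[Si](CC)(CC)CC)[C@@H](O[Si](CC)(CC)CC)CC[C@@](C)(CO[Si](CC)(CC)CC)[C@H]3CO[Si](c1ccccc1)(c1ccccc1)C(C)(C)C
F15 | step 18 | spiro cyclopentenol tetraol | OC1C=CC[C@@]12C(=O)OC[C@@]3([C@@H]2CCO)[C@@H](O)CC[C@@](C)(CO)[C@H]3CO[Si](c1ccccc1)(c1ccccc1)C(C)(C)C
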